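**Counting starters.** Decide first what to count as a chain starter: E as charged, or what X leaves of it.

| flask | G | E | X | remark | time |
|---|---|---|---|---|---|
| epsilon | 1.1 M | 62 mM | 5.6 mM | run made earlier |  |
| theta | 1.1 M | 97 mM | 5.6 mM | run made earlier |  |
| beta | 1.1 M | 44 mM | 11 mM | run made earlier |  |
| flask | 1.1 M | 44 mM | 5.6 mM |  | 30 min |

| run | time / min | J / % | G / % |
|---|---|---|---|
| epsilon | 1.33 | 3.9 | 97.3 |
| epsilon | 2.00 | 6.4 | 93.1 |
| epsilon | 3.00 | 8.0 | 92.6 |
| epsilon | 5.00 | 10.4 | 88.8 |
| epsilon | 8.00 | 18.3 | 82.1 |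
| epsilon | 12.0 | 24.5 | 75.8 |
| epsilon | 20.0 | 32.8 | 66.3 |
| theta | 1.33 | 4.3 | 94.6 |
| theta | 2.00 | 7.7 | 90.4 |
| theta | 3.00 | 11.6 | 90.2 |
| theta | 5.00 | 18.1 | 81.3 |
| theta | 8.00 | 25.8 | 75.1 |
| theta | 12.0 | 35.6 | 64.2 |
| theta | 20.0 | 49.0 | 50.7 |
| beta | 4.00 | 4.1 | 91.6 |
| beta | 8.00 | 11.1 | 90.6 |
| beta | 10.0 | 12.2 | 88.5 |
| beta | 15.0 | 16.0 | 83.0 |
| beta | 20.0 | 20.2 | 78.0 |

(scatter of a reading: 1 percentage point)

1. whether the average number of monomer units in a chain (chains begun, living or dead) reaches 40 by 30 min (yes / no)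
2. average number of monomer units in a chain (chains begun, living or dead) at 30 min

- the average divides the monomer in chains by the number of chains begun, living and dead together
- the earlier runs do not show the number of chains; that part of a forecast is a guess

Take ln(1/G)/t, with G the fraction of the charge left and t the time, at each run's last reading and divide by the E charged: theta gives 0.350 L mol⁻¹ min⁻¹ and beta 0.282 L mol⁻¹ min⁻¹, which is lower. Divide instead by E minus X, and epsilon, theta and beta read 0.364 L mol⁻¹ min⁻¹, 0.372 L mol⁻¹ min⁻¹ and 0.376 L mol⁻¹ min⁻¹. So call the mean of these readings κ, 0.371 L mol⁻¹ min⁻¹, and call E charged minus X charged the net charge n, which is 38.4 mM in this flask. That each net E begins one chain is a guess, since the runs show no chain count.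

**Length curve.** G then falls pseudo-first-order at s = κn, 0.0142 min⁻¹. Reckoned on n, the average length climbs at first at κ times the G charged, 0.408 min⁻¹. It bends around 1/s, 70.4 min, and runs towards the ceiling of G charged over n, 28.6. That ceiling lies below the 40 wanted, so on this guess your answer is no. At 30 min, your reckoned length is ceiling times (1 − exp(−st)), which gives 9.96.

**The forecast.** The forecast says no and 9, within 7.5 to 14, reasoning that “If every E starts a chain, DP ≈ 8.5”; its 9 lies below your 9.96.

**The result.** This flask gives no and 9.03. At 30.0 min, L stands at 0.00548 M, nearly all of the X charged. Dividing the flask's J, 31.6%, by n gives 9.06.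

    G + E → Q + J (k = 0.560 L mol⁻¹ min⁻¹)
    G + Q → J + Q, rate k2*[Q]*[G] (k = 0.380 L mol⁻¹ min⁻¹)
    E + X → L (k = 60.0 L mol⁻¹ min⁻¹)
    Q + G → D (k = 0.0140 L mol⁻¹ min⁻¹)

**Second flask.** Read the same flask at 20 min, and n with s gives 7.07. The computed length there is 6.82.

(The data were generated by integration for substances that don't exist; the scatter is artificial.)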